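**Plan**

- Retrosynthetic cuts, in order: C12–C13 (sp3–sp2 coupling), C9–C11 (Ireland–Claisen from a 7β-allylic acetate), C8–C17 (enolate methylation), C5–C20/C10–C20 (a ring-fusion cyclopropane that is later opened to the C10 methyl), ring B back to an anisole (Birch), C1–C10 (diazoketone–arene closure), and C4–aryl (α-arylation).
- Forward: ring A is closed onto a 3-methoxyphenyl group, and the arene becomes ring B by Birch reduction. Cyclopropanation and acid opening give the 10-methyl octalone. C17, then C11–C12, then the Z C13–C16 unit are added, and the 8(17)-en-7α-ol is made last from a 7α,8α-epoxide.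
- Enabling feature: the C19 oxymethyl on C4 and the C20 methyl on C10 are syn-diaxial on the β face of ring A, and ring B carries its only oxygen at C7, para to C10. A 7-methoxy arene therefore gives, after Birch reduction, a C5=C10 alkene homoallylic to the C19 hydroxyl and a masked C7 ketone that later opens the cyclopropane.
- Stereochemistry: C4 from Ni/BINAP arylation; C2 from C19-OH-directed hydride delivery; C10 from C19-OH-directed cyclopropanation; C5 from Li/NH3; C9 from the suprafacial Claisen shift of a 7β oxygen (Luche reduction); C7 from α-face epoxidation; 13Z from trans-hydroalumination/iodination of but-2-yn-1-ol.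

Key step: step 12

Assumption: locants follow labdane numbering (decalin C1–C10, C17 on C8, C18 = 4α-methyl, C19 = 4β-CH2O, C20 on C10, side chain C11–C16; β = the face of C20). The BINAP antipode is the one that delivers (S)-lactone 3; it is written as (S)-BINAP by analogy with the parent reaction, and the other antipode would be used if the sense proves opposite.

**Route**

Step 1
Reactants: 1 rac-3-methyldihydrofuran-2(3H)-one (α-methyl-γ-butyrolactone); 2 3-chloroanisole
Product: 3 (S)-3-(3-methoxyphenyl)-3-methyldihydrofuran-2(3H)-one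
Conditions: Ni(cod)2 (5 mol %), (S)-BINAP (8.5 mol %), NaHMDS, ZnBr2 (15 mol %), toluene/THF, 60 °C
Reagents that add atoms: none
Why: Nickel(0)/BINAP-catalysed enantioselective α-arylation of a lactone enolate with an aryl chloride is established for α-methyl-γ-butyrolactone, and the chiral Ni(aryl)(enolate) complex sets the C4 quaternary centre in the C–C reductive elimination.

Step 2
Reactants: 3 (S)-3-(3-methoxyphenyl)-3-methyldihydrofuran-2(3H)-one
Product: 4 (S)-2-(3-methoxyphenyl)-2-methylbutane-1,4-diol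
Conditions: LiAlH4, THF, 0 °C → rt
Reagents that add atoms: none
Why: Hydride reduction of a lactone to the diol does not touch the quaternary centre.

Step 3
Reactants: 4 (S)-2-(3-methoxyphenyl)-2-methylbutane-1,4-diol
Product: 5 (S)-4-(3-methoxyphenyl)-4-methyldihydrofuran-2(3H)-one
Conditions: TEMPO (10 mol %), PhI(OAc)2 (2.5 eq), CH2Cl2, rt
Reagents that add atoms: none
Why: TEMPO/PhI(OAc)2 oxidative lactonisation of a 1,4-diol oxidises the unhindered primary alcohol rather than the neopentyl one, and the lactol is oxidised on, so the carbonyl ends up at C2 and the ring oxygen on C19.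

Step 4
Reactants: 5 (S)-4-(3-methoxyphenyl)-4-methyldihydrofuran-2(3H)-one
Product: 8 (S)-4-(tert-butyldimethylsilyloxy)-3-(3-methoxyphenyl)-3-methylbutanoic acid, via potassium hydroxy carboxylate 6 (not isolated), via bis-TBS derivative 7 (not isolated)
Conditions: KOH, MeOH/H2O, rt, evaporate; TBSCl, imidazole, DMF, 40 °C; K2CO3, MeOH/THF/H2O, then citric acid to pH 4
Reagents that add atoms: potassium hydroxide [K+].[OH-]; tert-butyldimethylsilyl chloride CC(C)(C)[Si](C)(C)Cl
Why: Saponification, exhaustive silylation and selective solvolysis of the labile silyl ester is the standard way to trap a γ-hydroxy acid before it relactonises.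

Step 5
Reactants: 8 (S)-4-(tert-butyldimethylsilyloxy)-3-(3-methoxyphenyl)-3-methylbutanoic acid
Product: 10 (S)-5-(tert-butyldimethylsilyloxy)-1-diazo-4-(3-methoxyphenyl)-4-methylpentan-2-one, via mixed anhydride 9 (not isolated)
Conditions: i-BuOCOCl, N-methylmorpholine, THF, −15 °C; CH2N2, Et2O, 0 °C
Reagents that add atoms: diazomethane C=[N+]=[N-]
Why: Acylation of diazomethane by a mixed carbonic anhydride (first stage of an Arndt–Eistert sequence) gives the α-diazoketone and adds C1 under conditions mild enough for the silyl ether.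

Step 6
Reactants: 10 (S)-5-(tert-butyldimethylsilyloxy)-1-diazo-4-(3-methoxyphenyl)-4-methylpentan-2-one
Product: 13 (S)-4-(hydroxymethyl)-6-methoxy-4-methyl-3,4-dihydronaphthalen-2(1H)-one, via dihydroazulenone 11 (not isolated), via silyl tetralone 12 (not isolated)
Conditions: Rh2(pfb)4 (1 mol %), CH2Cl2, rt; TFA (0.2 eq), 0 °C; 48 % aq HF, MeCN, 0 °C
Reagents that add atoms: none
Why: Intramolecular Buchner reaction of the rhodium carbenoid at the arene bond remote from the methoxy group gives a dihydroazulenone that rearranges with trifluoroacetic acid to the 2-tetralone (C1–C10 bond para to OMe), and aqueous HF then frees the C19 hydroxyl.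

Step 7
Reactants: 13 (S)-4-(hydroxymethyl)-6-methoxy-4-methyl-3,4-dihydronaphthalen-2(1H)-one
Product: 14 (2R,4S)-4-(hydroxymethyl)-6-methoxy-4-methyl-1,2,3,4-tetrahydronaphthalen-2-ol
Conditions: Me4NBH(OAc)3, MeCN/AcOH (1:1), −30 → 0 °C
Reagents that add atoms: none
Why: In this hydroxyl-directed (Saksena–Evans) triacetoxyborohydride reduction the pseudoaxial C19 alkoxyborohydride should deliver hydride internally to the β face of the C2 ketone, so the new hydroxyl is α, trans to C19.

Step 8
Reactants: 14 (2R,4S)-4-(hydroxymethyl)-6-methoxy-4-methyl-1,2,3,4-tetrahydronaphthalen-2-ol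
Product: 15 bis(triisopropylsilyl) ether of 14 (2-O and 19-O)
Conditions: TIPSOTf, 2,6-lutidine, CH2Cl2, 0 °C → rt
Reagents that add atoms: triisopropylsilyl triflate CC(C)[Si](OS(=O)(=O)C(F)(F)F)(C(C)C)C(C)C
Why: Silylation with a silyl triflate and a hindered pyridine base is routine for both a secondary and a neopentyl primary hydroxyl.

Step 9
Reactants: 15 bis(triisopropylsilyl) ether of 14
Product: 16 [(1S,3R)-7-methoxy-1-methyl-3-(triisopropylsilyloxy)-1,2,3,4-tetrahydronaphthalen-1-yl]methanol
Conditions: HF·pyridine, pyridine, THF, 0 °C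
Reagents that add atoms: none
Why: Selective desilylation discriminates by steric access to silicon, so the primary TIPS ether should be cleaved well before the secondary one.

Step 10
Reactants: 16 [(1S,3R)-7-methoxy-1-methyl-3-(triisopropylsilyloxy)-1,2,3,4-tetrahydronaphthalen-1-yl]methanol
Product: 17 4β-(hydroxymethyl)-7-methoxy-4α-methyl-2α-(triisopropylsilyloxy)-1,2,3,4,6,9-hexahydronaphthalene (5(10),7-diene)
Conditions: Li, NH3(l), THF, t-BuOH, −78 → −33 °C; NH4Cl
Reagents that add atoms: none
Why: Birch reduction of the anisole protonates the two unsubstituted positions C6 and C9 (ortho and meta to OMe), leaving the C7=C8 enol ether and the tetrasubstituted C5=C10 alkene, while the TIPS ether and the alkoxide are inert.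

Step 11
Reactants: 17 Birch dienol ether
Product: 18 7,7-ethylenedioxy-4β-(hydroxymethyl)-4α-methyl-2α-(triisopropylsilyloxy)-Δ5(10)-octalin
Conditions: HOCH2CH2OH, TsOH·H2O (2 mol %), CH2Cl2, 0 °C → rt
Reagents that add atoms: ethylene glycol OCCO
Why: Mild acid-catalysed ketalisation of the enol ether (protonation at C8, capture of the C7 oxocarbenium ion by the diol) keeps the β,γ-alkene at C5–C10, as in 19-nor-steroid practice.

Step 12
Reactants: 18 7,7-ethylenedioxy-4β-(hydroxymethyl)-4α-methyl-2α-(triisopropylsilyloxy)-Δ5(10)-octalin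
Product: 19 7,7-ethylenedioxy-4β-(hydroxymethyl)-4α-methyl-5β,10β-methylene-2α-(triisopropylsilyloxy)decalin (propellane; cyclopropane C5–C10–C20)
Conditions: Et2Zn (5 eq), CH2I2 (10 eq), CH2Cl2, −10 °C → rt
Reagents that add atoms: diiodomethane ICI
Why: Diethylzinc converts the alcohol into a zinc alkoxide that binds the (iodomethyl)zinc carbenoid, and methylene is transferred to the tetrasubstituted C5=C10 alkene in a concerted syn [2+1] addition through the butterfly transition state (hydroxyl-directed Simmons–Smith/Furukawa cyclopropanation). The closest known case is the homoallylic-hydroxyl-directed cyclopropanation of Birch-derived steroidal 5(10)-enes used for angular methylation of 19-nor steroids. The cyclopropane C5–C10–C20 closes in this single cheletropic-type step, both new bonds (C5–C20 and C10–C20) forming on the same face. The two new stereocentres C5 and C10 are both set by C4, because the pseudoaxial C19–O–Zn tether reaches only the β face and so places C20 syn to C19. Face selectivity is the only selectivity needed, since C5=C10 is the sole alkene: the equatorial 2α-OTIPS group fixes C19 pseudoaxial and cannot itself bind zinc, and the ketal offers no one-sided director.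

Step 13
Reactants: 19 propellane ketal
Product: 21 4β-(hydroxymethyl)-4α,10β-dimethyl-2α-(triisopropylsilyloxy)-Δ5-octalin-7-one, via cyclopropyl ketone 20 (not isolated)
Conditions: 2 M aq HCl, THF, 40 °C
Reagents that add atoms: water O
Why: Acetal hydrolysis is followed by acid-catalysed homoconjugate opening of the β-cyclopropyl ketone, in which the C7 enol (toward C6) assists protonation at C20 and cleavage of the strained C5–C20 bond, leaving the β C10 methyl and the Δ5-7-one.

Step 14
Reactants: 21 Δ5-octalin-7-one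
Product: 22 4β-(hydroxymethyl)-4α,8α,10β-trimethyl-2α-(triisopropylsilyloxy)-Δ5-octalin-7-one
Conditions: LDA (2.2 eq), THF, −78 °C; MeI, −78 → −30 °C
Reagents that add atoms: iodomethane CI
Why: Kinetic deprotonation of an enone occurs at the α′ carbon (C8) to give the cross-conjugated dienolate, which is C-methylated anti to the axial C20 methyl (8α expected; this centre becomes sp2 again in step 16).

Step 15
Reactants: 22 8α-methyl-Δ5-octalin-7-one
Product: 23 4β-(hydroxymethyl)-4α,8α,10β-trimethyl-2α-(triisopropylsilyloxy)-5α-H-trans-decalin-7-one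
Conditions: LiHMDS (1.05 eq), THF, −78 °C; Li, NH3(l), t-BuOH (1 eq), −78 °C; NH4Cl
Reagents that add atoms: none
Why: Dissolving-metal (Stork) reduction of the octalone protonates the C5 β-carbanion axially from the α face to give the trans-fused decalone, the hydroxyl being turned into its lithium alkoxide first so that it cannot deliver a proton to the β face.

Step 16
Reactants: 23 trans-decalin-7-one
Product: 24 7-(trimethylsilyloxy)-Δ7 silyl enol ether of 23 carrying a C19 trimethylsilyl ether
Conditions: TMSCl, NaI, Et3N, MeCN, 40 °C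
Reagents that add atoms: chlorotrimethylsilane C[Si](C)(C)Cl
Why: Iodotrimethylsilane formed in situ with triethylamine gives the thermodynamic, more substituted silyl enol ether (C7=C8) and also silylates the C19 hydroxyl.

Step 17
Reactants: 24 bis-TMS enol ether
Product: 26 4β-(hydroxymethyl)-4α,8,10β-trimethyl-2α-(triisopropylsilyloxy)-5α-H-Δ8-octalin-7-one, via C19-OTMS enone 25 (not isolated)
Conditions: Pd(OAc)2 (1.1 eq), MeCN, rt; K2CO3 (cat.), MeOH
Reagents that add atoms: none
Why: In the Saegusa–Ito oxidation, palladation at C8 and β-hydride elimination from C9 give the endocyclic 8-methyl-Δ8-7-one, and methanolysis removes the labile TMS ether.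

Step 18
Reactants: 26 Δ8-octalin-7-one
Product: 27 4β-(hydroxymethyl)-4α,8,10β-trimethyl-2α-(triisopropylsilyloxy)-5α-H-Δ8-octalin-7β-ol
Conditions: NaBH4, CeCl3·7H2O, MeOH, −40 °C
Reagents that add atoms: none
Why: Luche reduction is 1,2-selective and hydride should add axially from the α face, giving the pseudoequatorial 7β-alcohol by analogy with steroidal Δ1- and Δ4-3-ketones.

Step 19
Reactants: 27 Δ8-7β,19-diol
Product: 28 7β,19-diacetate of 27
Conditions: Ac2O, pyridine, DMAP (cat.), CH2Cl2, rt
Reagents that add atoms: acetic anhydride CC(=O)OC(C)=O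
Why: Standard acetylation esterifies both the allylic 7β-hydroxyl (the Claisen handle, source of C11–C12) and the C19 hydroxyl (the acetate required in the target).

Step 20
Reactants: 28 7β,19-diacetate
Product: 31 19-acetoxy-2α-(triisopropylsilyloxy)-13,14,15,16-tetranorlabd-7-en-12-oic acid, via bis(ketene silyl acetal) 29 (not isolated), via silyl ester 30 (not isolated)
Conditions: LDA (3 eq), TBSCl, THF/DMPU, −78 °C → rt; toluene, 90 °C; AcOH/H2O/THF
Reagents that add atoms: none
Why: In the Ireland–Claisen rearrangement both acetates become ketene silyl acetals but only the allylic one can undergo the [3,3] shift, which is suprafacial and so turns the 7β C–O bond into the 9β C–C bond (9α-H) with the alkene moving to C7=C8, while aqueous work-up returns the C19 acetate and the free acid.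

Step 21
Reactants: 31 tetranorlabd-7-en-12-oic acid
Product: 33 12-hydroxy-2α-(triisopropylsilyloxy)-13,14,15,16-tetranorlabd-7-en-19-yl acetate, via mixed anhydride 32 (not isolated)
Conditions: i-BuOCOCl, N-methylmorpholine, THF, −15 °C; NaBH4, H2O, 0 °C
Reagents that add atoms: none
Why: Borohydride reduction of the mixed carbonic anhydride gives the primary alcohol and leaves the acetate, the silyl ether and the alkene alone.

Step 22
Reactants: 33 12-alcohol
Product: 34 12-iodo-2α-(triisopropylsilyloxy)-13,14,15,16-tetranorlabd-7-en-19-yl acetate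
Conditions: I2, PPh3, imidazole, CH2Cl2, 0 °C
Reagents that add atoms: iodine II
Why: Appel-type iodination converts the unhindered primary alcohol into the iodide by SN2.

Step 23
Reactants: 35 but-2-yn-1-ol
Product: 37 (Z)-3-iodobut-2-en-1-ol, via alkenylalanate 36 (not isolated)
Conditions: Red-Al, Et2O, 0 °C → rt; I2, THF, −78 °C
Reagents that add atoms: iodine II
Why: Red-Al trans-hydroalumination of a propargylic alcohol places aluminium on C3 in a five-membered alkoxyalanate, and iodinolysis with retention gives the Z iodoalkenol that fixes the C13=C14 geometry.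

Step 24
Reactants: 37 (Z)-3-iodobut-2-en-1-ol
Product: 38 (Z)-3-iodobut-2-en-1-yl acetate
Conditions: Ac2O, pyridine, CH2Cl2, 0 °C
Reagents that add atoms: acetic anhydride CC(=O)OC(C)=O
Why: Routine acetylation of the allylic alcohol.

Step 25
Reactants: 34 12-iodide; 38 (Z)-3-iodobut-2-en-1-yl acetate
Product: 40 2α-(triisopropylsilyloxy)labda-7,13Z-diene-15,19-diyl diacetate, via alkylzinc iodide 39 (not isolated)
Conditions: Zn dust, LiCl, THF, 40 °C; 38, PdCl2(dppf) (5 mol %), THF/DMA, rt
Reagents that add atoms: none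
Why: In this Negishi coupling zinc insertion into the primary iodide tolerates the esters, and palladium-catalysed coupling with the alkenyl iodide forms C12–C13 with retention of the Z geometry.

Step 26
Reactants: 40 labda-7,13Z-diene
Product: 41 7α,8α-epoxy-2α-(triisopropylsilyloxy)labd-13Z-ene-15,19-diyl diacetate
Conditions: mCPBA (1.05 eq), NaHCO3, CH2Cl2, −20 → 0 °C
Reagents that add atoms: 3-chloroperbenzoic acid OOC(=O)c1cccc(Cl)c1
Why: In the Prilezhaev epoxidation the ring alkene is more electron-rich than the side-chain alkene, which is deactivated by its allylic acetate as in geranyl acetate, and the peracid should attack the α face, away from the axial C20 methyl and the 9β chain.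

Step 27
Reactants: 41 7α,8α-epoxide
Product: 42 7α-hydroxy-2α-(triisopropylsilyloxy)labda-8(17),13Z-diene-15,19-diyl diacetate
Conditions: Cp2TiCl2 (2.5 eq), Mn dust, THF, rt; aq NaH2PO4
Reagents that add atoms: none
Why: Titanocene(III) (Nugent–RajanBabu) homolysis of the tertiary C8–O bond followed by hydrogen abstraction from the C17 methyl by a second Ti(III) (mixed disproportionation) gives the exocyclic alkene with the C7 oxygen left α, and esters are inert to the reagent.

Step 28
Reactants: 42 silyl-protected allylic alcohol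
Product: 43 2α,7α-dihydroxylabda-8(17),13Z-diene-15,19-diyl diacetate (CNP0171158.2)
Conditions: HF·pyridine, pyridine, THF, 0 °C → rt
Reagents that add atoms: none
Why: Buffered fluoride desilylation removes the TIPS ether without touching the acetates or the allylic alcohol.

**Compound list**

1 | rac-3-methyldihydrofuran-2(3H)-one | CC1CCOC1=O | starting material
2 | 3-chloroanisole | COc1cccc(Cl)c1 | starting material
3 | (S)-3-(3-methoxyphenyl)-3-methyldihydrofuran-2(3H)-one | COc1cccc(c1)[C@@]2(C)C(=O)OCC2 | intermediate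
4 | (S)-2-(3-methoxyphenyl)-2-methylbutane-1,4-diol | COc1cccc(c1)[C@@](C)(CO)CCO | intermediate
5 | (S)-4-(3-methoxyphenyl)-4-methyldihydrofuran-2(3H)-one | COc1cccc(c1)[C@@]2(C)COC(=O)C2 | intermediate
6 | potassium (S)-4-hydroxy-3-(3-methoxyphenyl)-3-methylbutanoate (not isolated) | COc1cccc(c1)[C@@](C)(CO)CC(=O)[O-].[K+] | intermediate
7 | TBS ester of 8 (not isolated) | COc1cccc(c1)[C@@](C)(CO[Si](C)(C)C(C)(C)C)CC(=O)O[Si](C)(C)C(C)(C)C | intermediate
8 | (S)-4-(tert-butyldimethylsilyloxy)-3-(3-methoxyphenyl)-3-methylbutanoic acid | COc1cccc(c1)[C@@](C)(CO[Si](C)(C)C(C)(C)C)CC(=O)O | intermediate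
9 | isobutyl carbonic anhydride of 8 (not isolated) | COc1cccc(c1)[C@@](C)(CO[Si](C)(C)C(C)(C)C)CC(=O)OC(=O)OCC(C)C | intermediate
10 | (S)-5-(tert-butyldimethylsilyloxy)-1-diazo-4-(3-methoxyphenyl)-4-methylpentan-2-one | COc1cccc(c1)[C@@](C)(CO[Si](C)(C)C(C)(C)C)CC(=O)C=[N+]=[N-] | intermediate
11 | (3S)-3-(tert-butyldimethylsilyloxymethyl)-5-methoxy-3-methyl-3,8a-dihydroazulen-1(2H)-one, C8a epimers (not isolated) | O=C1C[C@](C)(CO[Si](C)(C)C(C)(C)C)C2=CC(OC)=CC=CC12 | intermediate
12 | (S)-4-(tert-butyldimethylsilyloxymethyl)-6-methoxy-4-methyl-3,4-dihydronaphthalen-2(1H)-one (not isolated) | COc1ccc2c(c1)[C@@](C)(CO[Si](C)(C)C(C)(C)C)CC(=O)C2 | intermediate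
13 | (S)-4-(hydroxymethyl)-6-methoxy-4-methyl-3,4-dihydronaphthalen-2(1H)-one | COc1ccc2c(c1)[C@@](C)(CO)CC(=O)C2 | intermediate
14 | (2R,4S)-4-(hydroxymethyl)-6-methoxy-4-methyl-1,2,3,4-tetrahydronaphthalen-2-ol | COc1ccc2c(c1)[C@@](C)(CO)C[C@H](O)C2 | intermediate
15 | bis(triisopropylsilyl) ether of 14 | COc1ccc2c(c1)[C@@](C)(CO[Si](C(C)C)(C(C)C)C(C)C)C[C@H](O[Si](C(C)C)(C(C)C)C(C)C)C2 | intermediate
16 | [(1S,3R)-7-methoxy-1-methyl-3-(triisopropylsilyloxy)-1,2,3,4-tetrahydronaphthalen-1-yl]methanol | COc1ccc2c(c1)[C@@](C)(CO)C[C@H](O[Si](C(C)C)(C(C)C)C(C)C)C2 | intermediate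
17 | 4β-(hydroxymethyl)-7-methoxy-4α-methyl-2α-(triisopropylsilyloxy)-1,2,3,4,6,9-hexahydronaphthalene (5(10),7-diene) | COC1=CCC2=C(C1)[C@@](C)(CO)C[C@H](O[Si](C(C)C)(C(C)C)C(C)C)C2 | intermediate
18 | 7,7-ethylenedioxy-4β-(hydroxymethyl)-4α-methyl-2α-(triisopropylsilyloxy)-Δ5(10)-octalin | C1C2(OCCO2)CCC3=C1[C@@](C)(CO)C[C@H](O[Si](C(C)C)(C(C)C)C(C)C)C3 | intermediate
19 | 7,7-ethylenedioxy-4β-(hydroxymethyl)-4α-methyl-5β,10β-methylene-2α-(triisopropylsilyloxy)decalin | C1C2(OCCO2)CC[C@]3(C4)[C@@]14[C@@](C)(CO)C[C@H](O[Si](C(C)C)(C(C)C)C(C)C)C3 | intermediate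
20 | 4β-(hydroxymethyl)-4α-methyl-5β,10β-methylene-2α-(triisopropylsilyloxy)decalin-7-one (not isolated) | C1C(=O)CC[C@]3(C4)[C@@]14[C@@](C)(CO)C[C@H](O[Si](C(C)C)(C(C)C)C(C)C)C3 | intermediate
21 | 4β-(hydroxymethyl)-4α,10β-dimethyl-2α-(triisopropylsilyloxy)-Δ5-octalin-7-one | O=C1C=C2[C@@](C)(CO)C[C@H](O[Si](C(C)C)(C(C)C)C(C)C)C[C@]2(C)CC1 | intermediate
22 | 4β-(hydroxymethyl)-4α,8α,10β-trimethyl-2α-(triisopropylsilyloxy)-Δ5-octalin-7-one | O=C1C=C2[C@@](C)(CO)C[C@H](O[Si](C(C)C)(C(C)C)C(C)C)C[C@]2(C)C[C@@H]1C | intermediate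
23 | 4β-(hydroxymethyl)-4α,8α,10β-trimethyl-2α-(triisopropylsilyloxy)-5α-H-trans-decalin-7-one | O=C1C[C@H]2[C@@](C)(CO)C[C@H](O[Si](C(C)C)(C(C)C)C(C)C)C[C@]2(C)C[C@@H]1C | intermediate
24 | 7-(trimethylsilyloxy)-Δ7 enol ether of 23 with C19 trimethylsilyl ether | CC1=C(O[Si](C)(C)C)C[C@H]2[C@@](C)(CO[Si](C)(C)C)C[C@H](O[Si](C(C)C)(C(C)C)C(C)C)C[C@]2(C)C1 | intermediate
25 | C19 trimethylsilyl ether of 26 (not isolated) | O=C1C[C@H]2[C@@](C)(CO[Si](C)(C)C)C[C@H](O[Si](C(C)C)(C(C)C)C(C)C)C[C@]2(C)C=C1C | intermediate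
26 | 4β-(hydroxymethyl)-4α,8,10β-trimethyl-2α-(triisopropylsilyloxy)-5α-H-Δ8-octalin-7-one | O=C1C[C@H]2[C@@](C)(CO)C[C@H](O[Si](C(C)C)(C(C)C)C(C)C)C[C@]2(C)C=C1C | intermediate
27 | 4β-(hydroxymethyl)-4α,8,10β-trimethyl-2α-(triisopropylsilyloxy)-5α-H-Δ8-octalin-7β-ol | O[C@H]1C[C@H]2[C@@](C)(CO)C[C@H](O[Si](C(C)C)(C(C)C)C(C)C)C[C@]2(C)C=C1C | intermediate
28 | 7β,19-diacetate of 27 | CC(=O)O[C@H]1C[C@H]2[C@@](C)(COC(C)=O)C[C@H](O[Si](C(C)C)(C(C)C)C(C)C)C[C@]2(C)C=C1C | intermediate
29 | bis(ketene tert-butyldimethylsilyl acetal) of 28 (not isolated) | C=C(O[Si](C)(C)C(C)(C)C)O[C@H]1C[C@H]2[C@@](C)(COC(=C)O[Si](C)(C)C(C)(C)C)C[C@H](O[Si](C(C)C)(C(C)C)C(C)C)C[C@]2(C)C=C1C | intermediate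
30 | rearranged TBS ester still carrying the C19 ketene silyl acetal (not isolated) | CC1=CC[C@H]2[C@@](C)(COC(=C)O[Si](C)(C)C(C)(C)C)C[C@H](O[Si](C(C)C)(C(C)C)C(C)C)C[C@]2(C)[C@H]1CC(=O)O[Si](C)(C)C(C)(C)C | intermediate
31 | 19-acetoxy-2α-(triisopropylsilyloxy)-13,14,15,16-tetranorlabd-7-en-12-oic acid | CC1=CC[C@H]2[C@@](C)(COC(C)=O)C[C@H](O[Si](C(C)C)(C(C)C)C(C)C)C[C@]2(C)[C@H]1CC(=O)O | intermediate
32 | isobutyl carbonic anhydride of 31 (not isolated) | CC1=CC[C@H]2[C@@](C)(COC(C)=O)C[C@H](O[Si](C(C)C)(C(C)C)C(C)C)C[C@]2(C)[C@H]1CC(=O)OC(=O)OCC(C)C | intermediate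
33 | 12-hydroxy-2α-(triisopropylsilyloxy)-13,14,15,16-tetranorlabd-7-en-19-yl acetate | CC1=CC[C@H]2[C@@](C)(COC(C)=O)C[C@H](O[Si](C(C)C)(C(C)C)C(C)C)C[C@]2(C)[C@H]1CCO | intermediate
34 | 12-iodo-2α-(triisopropylsilyloxy)-13,14,15,16-tetranorlabd-7-en-19-yl acetate | CC1=CC[C@H]2[C@@](C)(COC(C)=O)C[C@H](O[Si](C(C)C)(C(C)C)C(C)C)C[C@]2(C)[C@H]1CCI | intermediate
35 | but-2-yn-1-ol | CC#CCO | starting material
36 | sodium cyclic alkoxy(alkenyl)alanate from 35 (not isolated) | CC1=CCO[Al-]1(OCCOC)OCCOC.[Na+] | intermediate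
37 | (Z)-3-iodobut-2-en-1-ol | C/C(I)=C/CO | intermediate
38 | (Z)-3-iodobut-2-en-1-yl acetate | CC(=O)OC/C=C(/C)I | intermediate
39 | alkylzinc iodide from 34 (not isolated) | CC1=CC[C@H]2[C@@](C)(COC(C)=O)C[C@H](O[Si](C(C)C)(C(C)C)C(C)C)C[C@]2(C)[C@H]1CC[Zn]I | intermediate
40 | 2α-(triisopropylsilyloxy)labda-7,13Z-diene-15,19-diyl diacetate | CC1=CC[C@H]2[C@@](C)(COC(C)=O)C[C@H](O[Si](C(C)C)(C(C)C)C(C)C)C[C@]2(C)[C@H]1CC/C(C)=C\COC(C)=O | intermediate
41 | 7α,8α-epoxy-2α-(triisopropylsilyloxy)labd-13Z-ene-15,19-diyl diacetate | C[C@@]12O[C@@H]1C[C@H]3[C@@](C)(COC(C)=O)C[C@H](O[Si](C(C)C)(C(C)C)C(C)C)C[C@]3(C)[C@H]2CC/C(C)=C\COC(C)=O | intermediate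
42 | 7α-hydroxy-2α-(triisopropylsilyloxy)labda-8(17),13Z-diene-15,19-diyl diacetate | C=C1[C@H](O)C[C@H]2[C@@](C)(COC(C)=O)C[C@H](O[Si](C(C)C)(C(C)C)C(C)C)C[C@]2(C)[C@H]1CC/C(C)=C\COC(C)=O | intermediate
43 | 2α,7α-dihydroxylabda-8(17),13Z-diene-15,19-diyl diacetate (CNP0171158.2) | C=C1[C@H](O)C[C@H]2[C@@](C)(COC(C)=O)C[C@H](O)C[C@]2(C)[C@H]1CC/C(C)=C\COC(C)=O | target

**Step count**

Total: 28 steps. Longest linear sequence: 26 steps (steps 1–22 and 25–28); steps 23–24 make the side-chain iodide 38.

**Steps most likely to fail, with fallbacks**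

Step 7. Hydride transfer inside the alkoxyborohydride has to pass through a seven-membered array, so slow internal delivery and competing intermolecular reduction may erode the facial selectivity at C2. The fallback sets out from 12, isolated by leaving out the HF stage of step 6. Sodium borohydride in methanol gives both C2 epimers, the 2α-alcohol F1 and the 2β-alcohol F2, which are separated. F2 is inverted by a Mitsunobu reaction with 4-nitrobenzoic acid to the 2α 4-nitrobenzoate F3, and methanolysis (K2CO3, MeOH) turns F3 into more F1, so both epimers converge. Silylation of F1 with TIPSOTf gives the mixed silyl ether F4, and its primary TBS ether is cleaved with CSA in MeOH to come back to the route at 16.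

Step 20. The sigmatropic shift starts from a pseudoequatorial C7–O bond and forms a bond next to the quaternary C10, so slow rearrangement with competing C-silylation or elimination of the allylic ester may result. The fallback sets out from 27 and uses the neutral Eschenmoser–Claisen variant (N,N-dimethylacetamide dimethyl acetal, xylene, 140 °C), which should give the 9β-acetamide F5. Any C19 ester formed on hydrolysis of the amide acetal is cleaved in the next step, where LiEt3BH reduces the amide to the 12,19-diol F6. Appel iodination at the unhindered C12 hydroxyl gives the iodo alcohol F7, and acetylation of the neopentyl hydroxyl returns to the route at 34.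

Step 27. The C8 radical may be trapped by titanium and lose the titanoxy group (deoxygenation back to the alkene), or hydrogen may be lost from C9 to give the endocyclic isomer. The fallback sets out from 41. Methanolysis (K2CO3, MeOH) removes both acetates to give the epoxy diol F8, which is isomerised with diethylaluminium 2,2,6,6-tetramethylpiperidide in toluene at 0 °C (syn removal of a C17 proton) to the triol F9. Selective acetylation of the two primary hydroxyls (AcCl, 2,4,6-collidine, CH2Cl2, −78 °C) returns to the route at 42.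

**Further compounds**

F1 | step 7 | (2R,4S)-4-(tert-butyldimethylsilyloxymethyl)-6-methoxy-4-methyl-1,2,3,4-tetrahydronaphthalen-2-ol (2α-alcohol) | COc1ccc2c(c1)[C@@](C)(CO[Si](C)(C)C(C)(C)C)C[C@H](O)C2
F2 | step 7 | C2 epimer of F1 (2β-alcohol) | COc1ccc2c(c1)[C@@](C)(CO[Si](C)(C)C(C)(C)C)C[C@@H](O)C2
F3 | step 7 | 2α 4-nitrobenzoate of F1 | COc1ccc2c(c1)[C@@](C)(CO[Si](C)(C)C(C)(C)C)C[C@H](OC(=O)c3ccc(cc3)[N+](=O)[O-])C2
F4 | step 7 | 2-O-triisopropylsilyl ether of F1 | COc1ccc2c(c1)[C@@](C)(CO[Si](C)(C)C(C)(C)C)C[C@H](O[Si](C(C)C)(C(C)C)C(C)C)C2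
F5 | step 20 | 19-hydroxy-N,N-dimethyl-2α-(triisopropylsilyloxy)-13,14,15,16-tetranorlabd-7-en-12-amide | CC1=CC[C@H]2[C@@](C)(CO)C[C@H](O[Si](C(C)C)(C(C)C)C(C)C)C[C@]2(C)[C@H]1CC(=O)N(C)C
F6 | step 20 | 2α-(triisopropylsilyloxy)-13,14,15,16-tetranorlabd-7-ene-12,19-diol | CC1=CC[C@H]2[C@@](C)(CO)C[C@H](O[Si](C(C)C)(C(C)C)C(C)C)C[C@]2(C)[C@H]1CCO
F7 | step 20 | 12-iodo-2α-(triisopropylsilyloxy)-13,14,15,16-tetranorlabd-7-en-19-ol | CC1=CC[C@H]2[C@@](C)(CO)C[C@H](O[Si](C(C)C)(C(C)C)C(C)C)C[C@]2(C)[C@H]1CCI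
F8 | step 27 | 7α,8α-epoxy-2α-(triisopropylsilyloxy)labd-13Z-ene-15,19-diol | C[C@@]12O[C@@H]1C[C@H]3[C@@](C)(CO)C[C@H](O[Si](C(C)C)(C(C)C)C(C)C)C[C@]3(C)[C@H]2CC/C(C)=C\CO
F9 | step 27 | 2α-(triisopropylsilyloxy)labda-8(17),13Z-diene-7α,15,19-triol | C=C1[C@H](O)C[C@H]2[C@@](C)(CO)C[C@H](O[Si](C(C)C)(C(C)C)C(C)C)C[C@]2(C)[C@H]1CC/C(C)=C\CO
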